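**Retrosynthetic overview**
- The strategy rests on the C3–C4 bond of the pyranone ring C. C3 (the carbon carrying the sulfated enol oxygen) and C4 (the carbonyl carbon) are adjacent oxygen-bearing carbons, so the bond is a masked 1,2-diol and is cut as a pinacol coupling of two aldehydes.
- Target ⇐ hydrogenolysis of three benzyl ethers ⇐ bis-sulfation of the 3- and 3'-hydroxyls ⇐ MOM removal ⇐ 3-hydroxyflavone ⇐ double oxidation of a flavan-3,4-diol.
- Flavan-3,4-diol ⇐ samarium diiodide ketyl–aldehyde coupling of an aryl aldehyde (future C4) with an α-aryloxy aldehyde (future C3).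
- Dialdehyde ⇐ reduction/re-oxidation of an aldehyde ester ⇐ Mitsunobu O1–C2 etherification of dibenzylated phloroglucinaldehyde with a ring-B mandelate (ring-B aldehyde + bromoform).
- Rings A and B are bought; ring C is the only ring formed (step 8) and is aromatised in step 9.

Key step: step 8

Assumption: the target is drawn as the free bis(hydrogen sulfate). Because aryl hydrogen sulfates are strong acids that hydrolyse on storage, the acid is released from its bis(triethylammonium) salt only in the last operation, cold. The target has no stereocentre, and all chiral intermediates are racemic.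

**Step 1**
Reactants: 1 2,4,6-trihydroxybenzaldehyde; 2 benzyl bromide
Product: 3 4,6-bis(benzyloxy)-2-hydroxybenzaldehyde
Conditions: BnBr (2.05 equiv), K2CO3 (2.1 equiv), DMF, 0 °C → rt
Reagents that add atoms: benzyl bromide (2), BrCc1ccccc1
Why: Williamson etherification should stop at the dibenzyl ether, because the last ortho hydroxyl is held in a hydrogen bond to the formyl oxygen and is the least nucleophilic.

**Step 2**
Reactants: 4 4-(benzyloxy)-3-hydroxybenzaldehyde
Product: 5 4-(benzyloxy)-3-(methoxymethoxy)benzaldehyde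
Conditions: MOMCl (1.5 equiv), i-Pr2NEt (2 equiv), CH2Cl2, 0 °C → rt
Reagents that add atoms: chloromethyl methyl ether, COCCl
Why: O-alkylation of the phenol with the chloromethyl ether (MOM protection) marks the future 3'-sulfate position with a base- and hydride-stable acetal that is orthogonal to benzyl.

**Step 3**
Reactants: 5 4-(benzyloxy)-3-(methoxymethoxy)benzaldehyde; 6 bromoform
Product: 7 racemic 2-[4-(benzyloxy)-3-(methoxymethoxy)phenyl]-2-hydroxyacetic acid
Conditions: CHBr3 (1.3 equiv), KOH (5 equiv), LiCl (2 equiv), 1,4-dioxane–H2O, 0–5 °C; then 1 M HCl to pH 3 at 0 °C, EtOAc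
Reagents that add atoms: bromoform (6), BrC(Br)Br; potassium hydroxide, [K+].[OH-]
Why: In this Jocic–Reeve-type one-carbon homologation the tribromomethyl anion adds to the aldehyde, the alkoxide closes to a gem-dibromo epoxide, and hydroxide opens it at the benzylic carbon; the acyl bromide hydrolyses to the mandelic acid, whose stereocentre is racemic and is later destroyed.

**Step 4**
Reactants: 7 racemic 2-[4-(benzyloxy)-3-(methoxymethoxy)phenyl]-2-hydroxyacetic acid
Product: 8 racemic methyl 2-[4-(benzyloxy)-3-(methoxymethoxy)phenyl]-2-hydroxyacetate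
Conditions: MeI (1.5 equiv), KHCO3 (1.5 equiv), DMF, rt
Reagents that add atoms: iodomethane, CI
Why: SN2 alkylation of the carboxylate under bicarbonate conditions should esterify the acid without touching the secondary hydroxyl or the MOM acetal.

**Step 5**
Reactants: 3 4,6-bis(benzyloxy)-2-hydroxybenzaldehyde; 8 racemic methyl 2-[4-(benzyloxy)-3-(methoxymethoxy)phenyl]-2-hydroxyacetate
Product: 9 racemic methyl 2-[3,5-bis(benzyloxy)-2-formylphenoxy]-2-[4-(benzyloxy)-3-(methoxymethoxy)phenyl]acetate
Conditions: PPh3 (1.5 equiv), DIAD (1.5 equiv, added last), THF, 0 °C → rt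
Reagents that add atoms: none
Why: In this Mitsunobu etherification the ortho-formyl phenol is acidic enough to protonate the betaine, and its phenoxide displaces the oxyphosphonium at the ester-activated benzylic carbon, forming the O1–C2 bond (inversion at a racemic centre, of no consequence).

**Step 6**
Reactants: 9 racemic methyl 2-[3,5-bis(benzyloxy)-2-formylphenoxy]-2-[4-(benzyloxy)-3-(methoxymethoxy)phenyl]acetate
Product: 10 racemic 2-[3,5-bis(benzyloxy)-2-(hydroxymethyl)phenoxy]-2-[4-(benzyloxy)-3-(methoxymethoxy)phenyl]ethan-1-ol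
Conditions: LiAlH4 (1.5 equiv), THF, 0 °C; then H2O, 15% NaOH, H2O
Reagents that add atoms: none
Why: Hydride reduction with LiAlH4 takes the ester and the aldehyde to the two primary carbinols, while the aryl ethers and the MOM acetal are inert and the basic work-up spares the electron-rich benzylic alcohol.

**Step 7**
Reactants: 10 racemic 2-[3,5-bis(benzyloxy)-2-(hydroxymethyl)phenoxy]-2-[4-(benzyloxy)-3-(methoxymethoxy)phenyl]ethan-1-ol
Product: 11 racemic 2-[1-[4-(benzyloxy)-3-(methoxymethoxy)phenyl]-2-oxoethoxy]-4,6-bis(benzyloxy)benzaldehyde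
Conditions: Dess–Martin periodinane (2.4 equiv), pyridine (6 equiv), CH2Cl2, 0 °C → rt; short silica plug, used at once
Reagents that add atoms: none
Why: Dess–Martin oxidation of both primary alcohols stops at the aldehyde, and the buffered, non-aqueous conditions should spare the enolisable α-aryloxy aldehyde.

**Step 8**
Reactants: 11 racemic 2-[1-[4-(benzyloxy)-3-(methoxymethoxy)phenyl]-2-oxoethoxy]-4,6-bis(benzyloxy)benzaldehyde
Product: 12 racemic 5,7-bis(benzyloxy)-2-[4-(benzyloxy)-3-(methoxymethoxy)phenyl]chromane-3,4-diol (mixture of diastereomers)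
Conditions: SmI2 (2.5 equiv, 0.1 M in THF) added over 2 h to 11 (0.005 M in THF), −78 → −20 °C, no HMPA, no proton donor; then aq. Rochelle salt
Reagents that add atoms: none
Why: Divalent samarium transfers one electron to the conjugated aromatic aldehyde, and the samarium-bound ketyl adds to the carbon of the tethered aliphatic aldehyde while the oxophilic metal bridges both oxygens; a second electron and aqueous work-up give the diol. This is the samarium diiodide pinacol cyclisation of dicarbonyl compounds to cyclic 1,2-diols, in its ketyl–aldehyde form. Ring C closes in a 6-exo-trig mode, the ketyl carbon C4 attacking C3 with the aldehyde oxygen outside the new ring. The new C3 and C4 centres are set by the samarium chelate, which should favour the 3,4-cis diol, and by the C2 aryl group, which should sit pseudo-equatorial (2,3-trans); no control is needed because C2, C3 and C4 all become sp2 in step 9. The step needs reduction of the aromatic aldehyde in preference to the α-aryloxy aldehyde (whose ketyl would expel the ring-A aryloxide) and cyclisation in preference to dimerisation; conjugation of the aryl aldehyde, the mild HMPA-free reductant, low temperature, and slow addition to a dilute solution are meant to secure both.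

**Step 9**
Reactants: 12 racemic 5,7-bis(benzyloxy)-2-[4-(benzyloxy)-3-(methoxymethoxy)phenyl]chromane-3,4-diol
Product: 14 5,7-bis(benzyloxy)-2-[4-(benzyloxy)-3-(methoxymethoxy)phenyl]-3-hydroxy-4H-chromen-4-one, via flavan-3,4-dione 13 (not isolated)
Conditions: IBX (3 equiv), DMSO, rt → 45 °C
Reagents that add atoms: none
Why: IBX oxidises vicinal diols to 1,2-diketones without C–C cleavage, and the 3,4-dione should enolise at once through C2–H into the aromatic 4-pyranone, which removes all three stereocentres and leaves the 3-hydroxyl free.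

**Step 10**
Reactants: 14 5,7-bis(benzyloxy)-2-[4-(benzyloxy)-3-(methoxymethoxy)phenyl]-3-hydroxy-4H-chromen-4-one
Product: 15 5,7-bis(benzyloxy)-2-[4-(benzyloxy)-3-hydroxyphenyl]-3-hydroxy-4H-chromen-4-one
Conditions: conc. HCl (cat.), MeOH–THF, 45 °C
Reagents that add atoms: none
Why: Acid-catalysed transacetalisation to methanol removes the MOM group under conditions mild enough for the benzyl ethers (including the acid-labile 5-O-benzyl), leaving exactly the two hydroxyls that are to be sulfated.

**Step 11**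
Reactants: 15 5,7-bis(benzyloxy)-2-[4-(benzyloxy)-3-hydroxyphenyl]-3-hydroxy-4H-chromen-4-one
Product: 16 bis(triethylammonium) 5,7-bis(benzyloxy)-2-[4-(benzyloxy)-3-(sulfonatooxy)phenyl]-4-oxo-4H-chromen-3-yl sulfate
Conditions: Et3N·SO3 (10 equiv), Et3N (4 equiv), DMF, 60 °C; Sephadex LH-20, MeOH
Reagents that add atoms: sulfur trioxide–triethylamine complex, CC[N+](CC)(CC)S(=O)(=O)[O-]
Why: O-sulfation with a sulfur trioxide–amine complex can only reach the two free hydroxyls, and excess reagent with heat should overcome the hydrogen bond of the 3-hydroxyl to the C4 carbonyl.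

**Step 12**
Reactants: 16 bis(triethylammonium) 5,7-bis(benzyloxy)-2-[4-(benzyloxy)-3-(sulfonatooxy)phenyl]-4-oxo-4H-chromen-3-yl sulfate
Product: 18 quercetin 3,3'-bissulfate (target), via bis(triethylammonium) quercetin 3,3'-bissulfate 17 (not isolated)
Conditions: H2 (1 atm), 10% Pd/C, MeOH–THF, rt; filter; Dowex 50W-X8 (H+ form), MeOH–H2O, 0 °C; freeze-dry
Reagents that add atoms: none
Why: Hydrogenolysis over Pd/C cleaves the three benzyl ethers while aryl and enol sulfate monoesters and the chromone double bond are inert, and cold cation exchange then trades triethylammonium for protons.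

**Compound list**
1 | 2,4,6-trihydroxybenzaldehyde | O=Cc1c(O)cc(O)cc1O | starting material
2 | benzyl bromide | BrCc1ccccc1 | starting material
3 | 4,6-bis(benzyloxy)-2-hydroxybenzaldehyde | O=Cc1c(O)cc(OCc2ccccc2)cc1OCc1ccccc1 | intermediate
4 | 4-(benzyloxy)-3-hydroxybenzaldehyde | O=Cc1ccc(OCc2ccccc2)c(O)c1 | starting material
5 | 4-(benzyloxy)-3-(methoxymethoxy)benzaldehyde | O=Cc1ccc(OCc2ccccc2)c(OCOC)c1 | intermediate
6 | bromoform | BrC(Br)Br | starting material
7 | racemic 2-[4-(benzyloxy)-3-(methoxymethoxy)phenyl]-2-hydroxyacetic acid | OC(C(=O)O)c1ccc(OCc2ccccc2)c(OCOC)c1 | intermediate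
8 | racemic methyl 2-[4-(benzyloxy)-3-(methoxymethoxy)phenyl]-2-hydroxyacetate | COC(=O)C(O)c1ccc(OCc2ccccc2)c(OCOC)c1 | intermediate
9 | racemic methyl 2-[3,5-bis(benzyloxy)-2-formylphenoxy]-2-[4-(benzyloxy)-3-(methoxymethoxy)phenyl]acetate | COC(=O)C(Oc1cc(OCc2ccccc2)cc(OCc2ccccc2)c1C=O)c1ccc(OCc2ccccc2)c(OCOC)c1 | intermediate
10 | racemic 2-[3,5-bis(benzyloxy)-2-(hydroxymethyl)phenoxy]-2-[4-(benzyloxy)-3-(methoxymethoxy)phenyl]ethan-1-ol | OCC(Oc1cc(OCc2ccccc2)cc(OCc2ccccc2)c1CO)c1ccc(OCc2ccccc2)c(OCOC)c1 | intermediate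
11 | racemic 2-[1-[4-(benzyloxy)-3-(methoxymethoxy)phenyl]-2-oxoethoxy]-4,6-bis(benzyloxy)benzaldehyde | O=CC(Oc1cc(OCc2ccccc2)cc(OCc2ccccc2)c1C=O)c1ccc(OCc2ccccc2)c(OCOC)c1 | intermediate
12 | racemic 5,7-bis(benzyloxy)-2-[4-(benzyloxy)-3-(methoxymethoxy)phenyl]chromane-3,4-diol, mixture of diastereomers | OC1c2c(OCc3ccccc3)cc(OCc3ccccc3)cc2OC(c2ccc(OCc3ccccc3)c(OCOC)c2)C1O | intermediate
13 | racemic 5,7-bis(benzyloxy)-2-[4-(benzyloxy)-3-(methoxymethoxy)phenyl]chromane-3,4-dione | O=C1C(=O)c2c(OCc3ccccc3)cc(OCc3ccccc3)cc2OC1c1ccc(OCc2ccccc2)c(OCOC)c1 | intermediate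
14 | 5,7-bis(benzyloxy)-2-[4-(benzyloxy)-3-(methoxymethoxy)phenyl]-3-hydroxy-4H-chromen-4-one | O=c1c(O)c(-c2ccc(OCc3ccccc3)c(OCOC)c2)oc2cc(OCc3ccccc3)cc(OCc3ccccc3)c12 | intermediate
15 | 5,7-bis(benzyloxy)-2-[4-(benzyloxy)-3-hydroxyphenyl]-3-hydroxy-4H-chromen-4-one | O=c1c(O)c(-c2ccc(OCc3ccccc3)c(O)c2)oc2cc(OCc3ccccc3)cc(OCc3ccccc3)c12 | intermediate
16 | bis(triethylammonium) 5,7-bis(benzyloxy)-2-[4-(benzyloxy)-3-(sulfonatooxy)phenyl]-4-oxo-4H-chromen-3-yl sulfate | O=c1c(OS(=O)(=O)[O-])c(-c2ccc(OCc3ccccc3)c(OS(=O)(=O)[O-])c2)oc2cc(OCc3ccccc3)cc(OCc3ccccc3)c12.CC[NH+](CC)CC.CC[NH+](CC)CC | intermediate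
17 | bis(triethylammonium) quercetin 3,3'-bissulfate | O=c1c(OS(=O)(=O)[O-])c(-c2ccc(O)c(OS(=O)(=O)[O-])c2)oc2cc(O)cc(O)c12.CC[NH+](CC)CC.CC[NH+](CC)CC | intermediate
18 | quercetin 3,3'-bissulfate | O=c1c(OS(=O)(=O)O)c(-c2ccc(O)c(OS(=O)(=O)O)c2)oc2cc(O)cc(O)c12 | target

**Step count**
Total steps: 12. Longest linear sequence: 11 steps (from 4 through steps 2–12).

**Steps most likely to fail**

1. Step 8. Electron transfer to the α-aryloxy aldehyde with expulsion of the ring-A aryloxide, or intermolecular ketyl dimerisation, may outrun ring closure. The fallback sets out from 11 and forms the same C3–C4 bond by metathesis.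
   - Double Wittig methylenation (Ph3P=CH2 from Ph3PCH3Br/KHMDS, THF, −78 → 0 °C) should give racemic 1,5-bis(benzyloxy)-3-{1-[4-(benzyloxy)-3-(methoxymethoxy)phenyl]allyloxy}-2-vinylbenzene F1.
   - Ring-closing metathesis with the second-generation Grubbs catalyst (CH2Cl2, 40 °C) should close ring C with loss of ethylene to racemic 5,7-bis(benzyloxy)-2-[4-(benzyloxy)-3-(methoxymethoxy)phenyl]-2H-chromene F2.
   - Dihydroxylation (OsO4 cat., NMO, acetone–H2O) anti to the C2 aryl group should give the 2,3-trans-3,4-cis diol, which is one diastereomer of 12, where the route is rejoined.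

2. Step 9. Glycol cleavage of the C3–C4 bond, or a stall at the ketol stage with over-oxidation of the enol on forcing, may erode the double oxidation. The fallback sets out from 12 and oxidises in two separate stages.
   - DDQ (1.1 equiv, 1,4-dioxane, rt) should take only the C4 carbinol, benzylic to the trioxygenated ring A, to racemic 5,7-bis(benzyloxy)-2-[4-(benzyloxy)-3-(methoxymethoxy)phenyl]-3-hydroxychroman-4-one F3.
   - Iodine with KOAc (EtOH, 70 °C) then dehydrogenates this dihydroflavonol through its enediol to flavonol 14, where the route is rejoined.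

3. Step 11. Incomplete sulfation of the hydrogen-bonded 3-hydroxyl and loss of sulfate during purification of the polar salt may leave mixtures. The fallback sets out from 15 and introduces both sulfates as neutral, chromatographable diesters.
   - 2,2,2-Trichloroethyl chlorosulfate (Et3N, DMAP, THF, 0 °C) should give 5,7-bis(benzyloxy)-2-{4-(benzyloxy)-3-[(2,2,2-trichloroethoxy)sulfonyloxy]phenyl}-4-oxo-4H-chromen-3-yl 2,2,2-trichloroethyl sulfate F4.
   - Reductive β-elimination with zinc dust and HCO2NH4 (MeOH–THF, rt) should unveil bis(ammonium) 5,7-bis(benzyloxy)-2-[4-(benzyloxy)-3-(sulfonatooxy)phenyl]-4-oxo-4H-chromen-3-yl sulfate F5.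
   - Co-evaporation with Et3N in MeOH drives off ammonia and gives 16, where the route is rejoined.

**Further compounds**
F1 | step 8 | racemic 1,5-bis(benzyloxy)-3-{1-[4-(benzyloxy)-3-(methoxymethoxy)phenyl]allyloxy}-2-vinylbenzene | C=CC(Oc1cc(OCc2ccccc2)cc(OCc2ccccc2)c1C=C)c1ccc(OCc2ccccc2)c(OCOC)c1
F2 | step 8 | racemic 5,7-bis(benzyloxy)-2-[4-(benzyloxy)-3-(methoxymethoxy)phenyl]-2H-chromene | C1=Cc2c(OCc3ccccc3)cc(OCc3ccccc3)cc2OC1c1ccc(OCc2ccccc2)c(OCOC)c1
F3 | step 9 | racemic 5,7-bis(benzyloxy)-2-[4-(benzyloxy)-3-(methoxymethoxy)phenyl]-3-hydroxychroman-4-one | O=C1c2c(OCc3ccccc3)cc(OCc3ccccc3)cc2OC(c2ccc(OCc3ccccc3)c(OCOC)c2)C1O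
F4 | step 11 | 5,7-bis(benzyloxy)-2-{4-(benzyloxy)-3-[(2,2,2-trichloroethoxy)sulfonyloxy]phenyl}-4-oxo-4H-chromen-3-yl 2,2,2-trichloroethyl sulfate | O=c1c(OS(=O)(=O)OCC(Cl)(Cl)Cl)c(-c2ccc(OCc3ccccc3)c(OS(=O)(=O)OCC(Cl)(Cl)Cl)c2)oc2cc(OCc3ccccc3)cc(OCc3ccccc3)c12
F5 | step 11 | bis(ammonium) 5,7-bis(benzyloxy)-2-[4-(benzyloxy)-3-(sulfonatooxy)phenyl]-4-oxo-4H-chromen-3-yl sulfate | O=c1c(OS(=O)(=O)[O-])c(-c2ccc(OCc3ccccc3)c(OS(=O)(=O)[O-])c2)oc2cc(OCc3ccccc3)cc(OCc3ccccc3)c12.[NH4+].[NH4+]
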